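**Retrosynthetic overview**
1. Target 8 is cut at the C–O bond of the sec-alkyl aryl ether between the middle and the propenyl-bearing arene, giving allylarene 6 and phenol 7 (enantioselective Markovnikov hydroaryloxylation, sets the (R) ether carbon).
2. Acetate 6 is cut at the benzylic C–OAc bond with inversion (Mitsunobu), giving threo alcohol 5.
3. Alcohol 5 comes from racemic α-aryloxy ketone 4 by transfer hydrogenation with dynamic kinetic resolution (sets both carbons of the acetoxypropyl unit).
4. Ketone 4 is cut at its C–OAr bond into bromo ketone 2 and 4-allyl-2,6-dimethoxyphenol 3; phenol 7 comes from 3 by alkene isomerisation.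
5. No ring is formed; the three arenes are bought intact.

Assumption: ketone 1 and phenol 3 are taken as catalogue chemicals; the target is read as (1S,2R) on the acetoxypropyl unit, (R) at the second ether carbon, and E at the alkene.

**Step 1**
Reactants: 1 1-(3,4,5-trimethoxyphenyl)propan-1-one
Product: 2 2-bromo-1-(3,4,5-trimethoxyphenyl)propan-1-one (racemic)
Conditions: CuBr2 (2.1 equiv), EtOAc/CHCl3 1:1, reflux
Reagents that add atoms: copper(II) bromide, [Cu+2].[Br-].[Br-]
Why: King–Ostrum α-bromination through the enol is selective for the α-carbon over the acyl-deactivated ring, and the racemic centre does not matter because it is reset in step 3.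

**Step 2**
Reactants: 2 2-bromo-1-(3,4,5-trimethoxyphenyl)propan-1-one; 3 4-allyl-2,6-dimethoxyphenol
Product: 4 2-[2,6-dimethoxy-4-(prop-2-en-1-yl)phenoxy]-1-(3,4,5-trimethoxyphenyl)propan-1-one (racemic)
Conditions: K2CO3 (2 equiv), butanone, reflux
Reagents that add atoms: none
Why: Williamson ether synthesis (SN2 of the phenoxide at the activated α-keto carbon) is the standard way to make this aryloxy ketone motif, and the allyl group is inert to carbonate.

**Step 3**
Reactants: 4 2-[2,6-dimethoxy-4-(prop-2-en-1-yl)phenoxy]-1-(3,4,5-trimethoxyphenyl)propan-1-one (racemic)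
Product: 5 (1R,2R)-2-[2,6-dimethoxy-4-(prop-2-en-1-yl)phenoxy]-1-(3,4,5-trimethoxyphenyl)propan-1-ol (threo)
Conditions: oxo-tethered RuCl[(S,S)-Ts-DENEB] (1 mol%), HCO2H/Et3N 1:1 (5 equiv), DMF, 45 °C
Reagents that add atoms: none
Why: Noyori–Ikariya asymmetric transfer hydrogenation with dynamic kinetic resolution: the amine epimerises the acidic α-aryloxy ketone carbon, the (S,S) catalyst delivers hydride to the carbonyl face that gives C1 (R) (aryl in the CH/π pocket, same sense as benzoin to (R,R)-hydrobenzoin), and the ketone enantiomer that can place its aryloxy group anti to the hydride (polar Felkin–Anh) reacts faster, so the threo (1R,2R) alcohol is expected; the outer-sphere catalyst leaves the allyl group alone.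

**Step 4**
Reactants: 5 (1R,2R)-2-[2,6-dimethoxy-4-(prop-2-en-1-yl)phenoxy]-1-(3,4,5-trimethoxyphenyl)propan-1-ol
Product: 6 (1S,2R)-2-[2,6-dimethoxy-4-(prop-2-en-1-yl)phenoxy]-1-(3,4,5-trimethoxyphenyl)propyl acetate (erythro)
Conditions: PPh3, DIAD, AcOH (1.8 equiv each), toluene, 0 °C → rt
Reagents that add atoms: acetic acid, CC(=O)O
Why: Mitsunobu esterification displaces the activated benzylic oxygen by acetate in an SN2 step with inversion, so one C–O bond formation turns threo (1R,2R) into erythro (1S,2R) and installs the acetate, while C2 is untouched.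

**Step 5**
Reactants: 3 4-allyl-2,6-dimethoxyphenol
Product: 7 2,6-dimethoxy-4-[(1E)-prop-1-en-1-yl]phenol
Conditions: Grotjahn-type catalyst [CpRu(κ2-P,N-phosphinoimidazole)(MeCN)]PF6 (1 mol%), acetone, 60 °C
Reagents that add atoms: none
Why: Ru-catalysed one-position alkene isomerisation moves the double bond into conjugation with the arene and gives the thermodynamic E isomer with high selectivity; the free phenol is tolerated.

**Step 6**
Reactants: 6 (1S,2R)-2-[2,6-dimethoxy-4-(prop-2-en-1-yl)phenoxy]-1-(3,4,5-trimethoxyphenyl)propyl acetate; 7 2,6-dimethoxy-4-[(1E)-prop-1-en-1-yl]phenol (2.5 equiv)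
Product: 8 (1S,2R)-2-{2,6-dimethoxy-4-[(2R)-2-{2,6-dimethoxy-4-[(1E)-prop-1-en-1-yl]phenoxy}propyl]phenoxy}-1-(3,4,5-trimethoxyphenyl)propyl acetate
Conditions: Co(II) complex of trans-N,N'-bis[3-(3,5-di-tert-butylphenyl)-5-tert-butylsalicylidene]cyclohexane-1,2-diamine (5 mol%, enantiomer chosen for the (R) configuration at the new ether carbon), N-fluoro-2,4,6-trimethylpyridinium triflate (1.3 equiv), PhSiH3 (1.2 equiv), PhCF3, −20 → 0 °C, Ar
Reagents that add atoms: none
Why: Proposed new method: an intermolecular, catalyst-controlled enantioselective Markovnikov hydroaryloxylation of an unactivated allylarene with a hindered phenol by Co–H hydrogen-atom transfer and radical–polar crossover, in which Co(III)–H (from Co(II), the N–F oxidant and the silane) gives H• to the terminal CH2 of 6, the secondary radical is captured by the chiral Co(salen) and oxidised to a sec-alkyl–Co(IV) species whose two diastereomers interconvert by Co–C homolysis, and phenol 7 (collidine as general base) displaces cobalt by SN2 with inversion from the faster-reacting diastereomer, the 3,3'-aryl walls telling CH3 from CH2Ar so that the (R) ether carbon is set by the catalyst (the sense cannot be predicted, so it is calibrated first on a simple allylarene/phenol pair); the bulky Co–H should prefer the monosubstituted alkene over the 1,2-disubstituted propenyl groups, the neutral phenol should survive the mild N–F oxidant, and the closest known reaction type is the Co(salen)/N-fluoropyridinium/silane Mukaiyama-type hydroalkoxylation of terminal alkenes with alcohols, including its enantioselective intramolecular versions.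

**Compound list**
1 | 1-(3,4,5-trimethoxyphenyl)propan-1-one | CCC(=O)c1cc(OC)c(OC)c(OC)c1 | starting material
2 | 2-bromo-1-(3,4,5-trimethoxyphenyl)propan-1-one (racemic) | CC(Br)C(=O)c1cc(OC)c(OC)c(OC)c1 | intermediate
3 | 4-allyl-2,6-dimethoxyphenol | C=CCc1cc(OC)c(O)c(OC)c1 | starting material
4 | 2-[2,6-dimethoxy-4-(prop-2-en-1-yl)phenoxy]-1-(3,4,5-trimethoxyphenyl)propan-1-one (racemic) | C=CCc1cc(OC)c(OC(C)C(=O)c2cc(OC)c(OC)c(OC)c2)c(OC)c1 | intermediate
5 | (1R,2R)-2-[2,6-dimethoxy-4-(prop-2-en-1-yl)phenoxy]-1-(3,4,5-trimethoxyphenyl)propan-1-ol | C=CCc1cc(OC)c(O[C@H](C)[C@H](O)c2cc(OC)c(OC)c(OC)c2)c(OC)c1 | intermediate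
6 | (1S,2R)-2-[2,6-dimethoxy-4-(prop-2-en-1-yl)phenoxy]-1-(3,4,5-trimethoxyphenyl)propyl acetate | C=CCc1cc(OC)c(O[C@H](C)[C@@H](OC(C)=O)c2cc(OC)c(OC)c(OC)c2)c(OC)c1 | intermediate
7 | 2,6-dimethoxy-4-[(1E)-prop-1-en-1-yl]phenol | C/C=C/c1cc(OC)c(O)c(OC)c1 | intermediate
8 | (1S,2R)-2-{2,6-dimethoxy-4-[(2R)-2-{2,6-dimethoxy-4-[(1E)-prop-1-en-1-yl]phenoxy}propyl]phenoxy}-1-(3,4,5-trimethoxyphenyl)propyl acetate | C/C=C/c1cc(OC)c(O[C@H](C)Cc2cc(OC)c(O[C@H](C)[C@@H](OC(C)=O)c3cc(OC)c(OC)c(OC)c3)c(OC)c2)c(OC)c1 | target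

**Count**
Total steps: 6. Longest linear sequence: 5 (steps 1, 2, 3, 4, 6); step 5 is a one-step side branch.

**Three steps most likely to fail**

Step 6 (the proposed new reaction). The risks are incomplete catalyst control at the new ether carbon (giving an epimer that is hard to separate), hydrogen-atom transfer to the propenyl group of 7 or 8, Co–H isomerisation of the allyl group of 6, hydrofluorination, and oxidation of the electron-rich phenol. The fallback uses known chemistry and sets out from 6. Tsuji–Wacker oxidation (PdCl2, CuCl, O2, DMF/H2O) gives the methyl ketone (1S,2R)-2-[2,6-dimethoxy-4-(2-oxopropyl)phenoxy]-1-(3,4,5-trimethoxyphenyl)propyl acetate F7. An (S)-selective ketoreductase (screened panel, NADPH recycled with isopropanol, buffer/DMSO, 30 °C) reduces it to (1S,2R)-2-{4-[(2S)-2-hydroxypropyl]-2,6-dimethoxyphenoxy}-1-(3,4,5-trimethoxyphenyl)propyl acetate F8. Mitsunobu etherification of F8 with phenol 7 (PPh3, DIAD, toluene) inverts the carbinol to the (R) ether and comes back to the route at 8.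

Step 3 (transfer hydrogenation with dynamic kinetic resolution). The risks are slow epimerisation of 4 under the amine conditions and a low or reversed threo preference, since the threo outcome is argued by analogy rather than secured for this substrate. The fallback is a chiral-pool sequence that sets out from 3. Mitsunobu etherification of 3 with ethyl (S)-lactate (PPh3, DIAD, THF, inversion) gives ethyl (2R)-2-[2,6-dimethoxy-4-(prop-2-en-1-yl)phenoxy]propanoate F1. MeNH(OMe)·HCl with iPrMgCl (THF, −20 °C) gives the Weinreb amide (2R)-2-[2,6-dimethoxy-4-(prop-2-en-1-yl)phenoxy]-N-methoxy-N-methylpropanamide F2. Commercial 3,4,5-trimethoxyphenylmagnesium bromide (THF, 0 °C) gives the enantioenriched ketone (2R)-2-[2,6-dimethoxy-4-(prop-2-en-1-yl)phenoxy]-1-(3,4,5-trimethoxyphenyl)propan-1-one F3. Chelation-controlled reduction with Zn(BH4)2 (Et2O, −30 °C) gives the erythro alcohol (1S,2R)-2-[2,6-dimethoxy-4-(prop-2-en-1-yl)phenoxy]-1-(3,4,5-trimethoxyphenyl)propan-1-ol F4. Ac2O/pyridine/DMAP then acetylates F4, and the sequence comes back to the route at 6, bypassing steps 3 and 4.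

Step 4 (Mitsunobu inversion at the hindered benzylic carbinol). The risks are elimination to the enol ether, partial ionisation of the benzylic position with loss of diastereomeric purity, and sluggish reaction with the weakly acidic acetic acid. The fallback sets out from 5 and replaces the SN2 inversion by an oxidation and a chelate-controlled carbonyl reduction. Dess–Martin periodinane (CH2Cl2, NaHCO3, 0 °C) oxidises 5 to (2R)-2-[2,6-dimethoxy-4-(prop-2-en-1-yl)phenoxy]-1-(3,4,5-trimethoxyphenyl)propan-1-one F5 (same structure as F3). Zn(BH4)2 (Et2O, −30 °C) reduces it to the erythro alcohol (1S,2R)-2-[2,6-dimethoxy-4-(prop-2-en-1-yl)phenoxy]-1-(3,4,5-trimethoxyphenyl)propan-1-ol F6 (same structure as F4). Ac2O/pyridine/DMAP then comes back to the route at 6.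

**Further compounds**
F1 | step 3 | ethyl (2R)-2-[2,6-dimethoxy-4-(prop-2-en-1-yl)phenoxy]propanoate | C=CCc1cc(OC)c(O[C@H](C)C(=O)OCC)c(OC)c1
F2 | step 3 | (2R)-2-[2,6-dimethoxy-4-(prop-2-en-1-yl)phenoxy]-N-methoxy-N-methylpropanamide | C=CCc1cc(OC)c(O[C@H](C)C(=O)N(C)OC)c(OC)c1
F3 | step 3 | (2R)-2-[2,6-dimethoxy-4-(prop-2-en-1-yl)phenoxy]-1-(3,4,5-trimethoxyphenyl)propan-1-one | C=CCc1cc(OC)c(O[C@H](C)C(=O)c2cc(OC)c(OC)c(OC)c2)c(OC)c1
F4 | step 3 | (1S,2R)-2-[2,6-dimethoxy-4-(prop-2-en-1-yl)phenoxy]-1-(3,4,5-trimethoxyphenyl)propan-1-ol | C=CCc1cc(OC)c(O[C@H](C)[C@@H](O)c2cc(OC)c(OC)c(OC)c2)c(OC)c1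
F5 | step 4 | (2R)-2-[2,6-dimethoxy-4-(prop-2-en-1-yl)phenoxy]-1-(3,4,5-trimethoxyphenyl)propan-1-one | C=CCc1cc(OC)c(O[C@H](C)C(=O)c2cc(OC)c(OC)c(OC)c2)c(OC)c1
F6 | step 4 | (1S,2R)-2-[2,6-dimethoxy-4-(prop-2-en-1-yl)phenoxy]-1-(3,4,5-trimethoxyphenyl)propan-1-ol | C=CCc1cc(OC)c(O[C@H](C)[C@@H](O)c2cc(OC)c(OC)c(OC)c2)c(OC)c1
F7 | step 6 | (1S,2R)-2-[2,6-dimethoxy-4-(2-oxopropyl)phenoxy]-1-(3,4,5-trimethoxyphenyl)propyl acetate | CC(=O)Cc1cc(OC)c(O[C@H](C)[C@@H](OC(C)=O)c2cc(OC)c(OC)c(OC)c2)c(OC)c1
F8 | step 6 | (1S,2R)-2-{4-[(2S)-2-hydroxypropyl]-2,6-dimethoxyphenoxy}-1-(3,4,5-trimethoxyphenyl)propyl acetate | C[C@H](O)Cc1cc(OC)c(O[C@H](C)[C@@H](OC(C)=O)c2cc(OC)c(OC)c(OC)c2)c(OC)c1
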